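**Retrosynthetic overview**
- The furan ring of the benzofuran is closed last, by dehydrogenative C2–O cyclisation of a 2'-hydroxyisoflavone. The isoflavone comes from Suzuki–Miyaura coupling of a 5,7-dibenzyloxy-3-iodochromone (rings A and C, from phloroacetophenone) with a ring B boronate.
- Ring B carries the finished dihydrofuran before the coupling. It is made in one flask from a monocyclic fluoroarene and a chiral epoxide: an aryllithium opens the strained epoxide (aryl–CH2 bond) and the alkoxide so set free displaces fluoride (aryl–O bond).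
- Enabling feature: in ring B the carbon that carries the dihydrofuran CH2 (C3') lies between the two oxygen-bearing carbons C2' and C4'. With fluorine standing in for the C4' oxygen, that C–H is the most acidic one of the arene, and the same fluorine is then the leaving group for ring closure.
- The only stereocentre comes from the chiral pool (methyl (S)-glycerate acetonide) and is never a reaction centre.
- Order of ring formation: dihydrofuran, then pyranone ring C, then furan.

Key step: step 6

Remark: the stereocentre is S in the target (ranking O > C(CH3)2O > CH2 > H); the same ranking holds in every intermediate, so the descriptor stays S throughout.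

**Route**

Step 1
Reactants: 1 methyl (S)-2,2-dimethyl-1,3-dioxolane-4-carboxylate
Product: 2 (S)-2-(2,2-dimethyl-1,3-dioxolan-4-yl)propan-2-ol
Conditions: MeMgBr (3 equiv), THF, 0 °C to rt; aq NH4Cl work-up
Reagents that add atoms: methylmagnesium bromide, C[Mg]Br
Why: Double Grignard addition to the ester should give the tertiary alcohol, and the stereocentre, which is not a reaction centre, is carried over from the chiral pool.

Step 2
Reactants: 2 (S)-2-(2,2-dimethyl-1,3-dioxolan-4-yl)propan-2-ol
Product: 3 (S)-4-[2-(methoxymethoxy)propan-2-yl]-2,2-dimethyl-1,3-dioxolane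
Conditions: MOMCl (3 equiv), i-Pr2NEt (4 equiv), NaI (cat.), 1,2-dichloroethane, 60 °C
Reagents that add atoms: chloromethyl methyl ether, COCCl
Why: Iodide-assisted O-alkylation of the hindered tertiary alcohol (MOM ether formation) masks the oxygen that would otherwise compete in step 6, and an acetal ether cannot migrate under the basic conditions used there.

Step 3
Reactants: 3 (S)-4-[2-(methoxymethoxy)propan-2-yl]-2,2-dimethyl-1,3-dioxolane
Product: 4 (S)-3-(methoxymethoxy)-3-methylbutane-1,2-diol
Conditions: AcOH/H2O (4:1), 40 °C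
Reagents that add atoms: none
Why: The terminal isopropylidene ketal should be hydrolysed by aqueous acetic acid much faster than the MOM ether (selective acetal hydrolysis), so the 1,2-diol is freed without loss of the MOM group.

Step 4
Reactants: 4 (S)-3-(methoxymethoxy)-3-methylbutane-1,2-diol
Product: 6 (S)-2-[2-(methoxymethoxy)propan-2-yl]oxirane, via primary monotosylate 5 (not isolated)
Conditions: NaH (2.2 equiv), N-tosylimidazole (1.05 equiv), THF, 0 °C to rt
Reagents that add atoms: none
Why: The primary hydroxyl should be sulfonylated selectively and the neighbouring secondary alkoxide then closes the ring by intramolecular Williamson displacement (one-pot epoxide formation from a 1,2-diol), which leaves the C–O bond of the stereocentre intact, so the configuration is retained.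

Step 5
Reactants: 7 3-fluorophenol
Product: 8 1-fluoro-3-(methoxymethoxy)benzene
Conditions: MOMCl (1.2 equiv), i-Pr2NEt, CH2Cl2, 0 °C to rt
Reagents that add atoms: chloromethyl methyl ether, COCCl
Why: O-Alkylation of the phenol (MOM ether formation) installs the group that directs both later metalations and is removable in the presence of benzyl ethers.

Step 6
Reactants: 8 1-fluoro-3-(methoxymethoxy)benzene; 6 (S)-2-[2-(methoxymethoxy)propan-2-yl]oxirane
Product: 11 (S)-4-(methoxymethoxy)-2-[2-(methoxymethoxy)propan-2-yl]-2,3-dihydro-1-benzofuran, via aryllithium 9 (not isolated), via lithium fluoroalkoxide 10 (not isolated)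
Conditions: 8 (1.3 equiv), s-BuLi (1.25 equiv), THF, −78 °C; then 6 (1.0 equiv), BF3·OEt2 (1.3 equiv), −78 °C; then KOtBu (4 equiv), DMPU, −78 to 65 °C, one flask
Reagents that add atoms: none
Why: s-BuLi should remove the one proton of 8 that lies between the fluorine and the OMOM oxygen (directed ortho metalation by two cooperating groups), and aryllithium 9 then opens the BF3-activated epoxide by SN2 attack at its unsubstituted CH2 carbon, so that release of ring strain drives formation of the aryl–CH2 bond. Once KOtBu has taken the boron off the oxygen and DMPU has been added, the alkoxide of 10 displaces the neighbouring fluoride by addition–elimination (SNAr) and so forms the aryl–O bond; the dihydrofuran closes by 5-exo attack on the fluorine-bearing ipso carbon. The closest known chemistry is the two-stage preparation of 2-substituted 2,3-dihydrobenzofurans from ortho-lithiated fluoroarenes and epoxides followed by base-induced fluoride displacement, telescoped here into one flask. No stereocentre is created: the S centre of 6 becomes C2 of the dihydrofuran with retention, because neither bond-forming event takes place at it. The step needs site selectivity twice, and the substrate secures both: the F / C–H / OMOM sequence of 8 makes the central C–H the most acidic one, and only the fluorine-bearing carbon is within reach of the tethered alkoxide (if the base instead deprotonated beside fluorine, the aryne so formed could be trapped only at that same carbon and would give the same ring). The tertiary oxygen is carried as a MOM ether so that it can neither quench 9 nor compete through a six-membered ring closure.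

Step 7
Reactants: 11 (S)-4-(methoxymethoxy)-2-[2-(methoxymethoxy)propan-2-yl]-2,3-dihydro-1-benzofuran
Product: 13 2-[(S)-4-(methoxymethoxy)-2-[2-(methoxymethoxy)propan-2-yl]-2,3-dihydro-1-benzofuran-5-yl]-4,4,5,5-tetramethyl-1,3,2-dioxaborolane, via C5 aryllithium 12 (not isolated)
Conditions: s-BuLi (1.3 equiv), TMEDA (1.3 equiv), THF, −78 °C; then i-PrOBpin (1.5 equiv), −78 °C to rt
Reagents that add atoms: 2-isopropoxy-4,4,5,5-tetramethyl-1,3,2-dioxaborolane, CC(C)OB1OC(C)(C)C(C)(C)O1
Why: The aryl OMOM group is the strongest director on the ring and C5 is its only free ortho position (directed ortho metalation, then borylation), so boron should enter at the carbon that will be bonded to C3 of the chromone.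

Step 8
Reactants: 14 2',4',6'-trihydroxyacetophenone
Product: 15 1-[2,4-bis(benzyloxy)-6-hydroxyphenyl]ethan-1-one
Conditions: BnBr (2.1 equiv), K2CO3 (2.2 equiv), DMF, rt
Reagents that add atoms: benzyl bromide, BrCc1ccccc1
Why: Williamson etherification should benzylate the two free hydroxyls, while the hydroxyl that is hydrogen-bonded to the acetyl carbonyl stays unreacted.

Step 9
Reactants: 15 1-[2,4-bis(benzyloxy)-6-hydroxyphenyl]ethan-1-one
Product: 17 5,7-bis(benzyloxy)-3-iodo-4H-chromen-4-one, via enaminone 16 (not isolated)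
Conditions: N,N-dimethylformamide dimethyl acetal (3 equiv), 95 °C; then I2 (1.5 equiv), CHCl3, rt
Reagents that add atoms: N,N-dimethylformamide dimethyl acetal, COC(OC)N(C)C; iodine, II
Why: Condensation of the methyl ketone with the amide acetal gives the enaminone, and iodine then triggers ring closure by the phenol with loss of dimethylamine and iodination at C3 (enaminone iodocyclisation to a 3-iodochromone).

Step 10
Reactants: 17 5,7-bis(benzyloxy)-3-iodo-4H-chromen-4-one; 13 2-[(S)-4-(methoxymethoxy)-2-[2-(methoxymethoxy)propan-2-yl]-2,3-dihydro-1-benzofuran-5-yl]-4,4,5,5-tetramethyl-1,3,2-dioxaborolane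
Product: 18 5,7-bis(benzyloxy)-3-[(S)-4-(methoxymethoxy)-2-[2-(methoxymethoxy)propan-2-yl]-2,3-dihydro-1-benzofuran-5-yl]-4H-chromen-4-one
Conditions: Pd(dppf)Cl2 (5 mol %; dppf = 1,1'-bis(diphenylphosphino)ferrocene), K2CO3 (2 equiv), 1,4-dioxane/H2O (5:1), 80 °C
Reagents that add atoms: none
Why: Suzuki–Miyaura coupling of a 3-iodochromone with an ortho-alkoxyaryl boronate is a standard isoflavone synthesis, and the mild carbonate base should spare the pyranone ring.

Step 11
Reactants: 18 5,7-bis(benzyloxy)-3-[(S)-4-(methoxymethoxy)-2-[2-(methoxymethoxy)propan-2-yl]-2,3-dihydro-1-benzofuran-5-yl]-4H-chromen-4-one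
Product: 19 5,7-bis(benzyloxy)-3-[(S)-4-hydroxy-2-(2-hydroxypropan-2-yl)-2,3-dihydro-1-benzofuran-5-yl]-4H-chromen-4-one
Conditions: HCl (1.25 M in MeOH), 45 °C
Reagents that add atoms: none
Why: Acid-catalysed acetal exchange with methanol should remove both MOM groups (MOM ether cleavage) while the benzyl ethers and the non-benzylic C–O bonds of the dihydrofuran stay intact.

Step 12
Reactants: 19 5,7-bis(benzyloxy)-3-[(S)-4-hydroxy-2-(2-hydroxypropan-2-yl)-2,3-dihydro-1-benzofuran-5-yl]-4H-chromen-4-one
Product: 21 5,7-di-O-benzyl ether of the target, via cis-fused oxa-Michael adduct 20 (not isolated)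
Conditions: DDQ (1.5 equiv), 1,4-dioxane, rt to 50 °C
Reagents that add atoms: none
Why: The 2'-hydroxyl adds to C2 of the chromone and DDQ abstracts the hydride of the resulting acetal-type C2–H, after which loss of the C3 proton gives the furan ring (dehydrogenative cyclisation of a 2'-hydroxyisoflavone to a coumaronochromone); the ether C–H bonds of the dihydrofuran are far less hydridic and should survive at this temperature.

Step 13
Reactants: 21 5,7-di-O-benzyl ether of the target
Product: 22 target CNP0193284.1
Conditions: H2 (1 atm), palladium on carbon (Pd/C, 10 wt %), EtOAc/MeOH (1:1), rt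
Reagents that add atoms: none
Why: Hydrogenolysis of the two aryl benzyl ethers should free the 5- and 7-hydroxyls without touching the fully substituted furan double bond, the non-benzylic C–O bonds of the dihydrofuran or the stereocentre.

**Compound list**

1 | methyl (S)-2,2-dimethyl-1,3-dioxolane-4-carboxylate | COC(=O)[C@@H]1COC(C)(C)O1 | starting material
2 | (S)-2-(2,2-dimethyl-1,3-dioxolan-4-yl)propan-2-ol | CC(C)(O)[C@@H]1COC(C)(C)O1 | intermediate
3 | (S)-4-[2-(methoxymethoxy)propan-2-yl]-2,2-dimethyl-1,3-dioxolane | COCOC(C)(C)[C@@H]1COC(C)(C)O1 | intermediate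
4 | (S)-3-(methoxymethoxy)-3-methylbutane-1,2-diol | COCOC(C)(C)[C@@H](O)CO | intermediate
5 | (S)-2-hydroxy-3-(methoxymethoxy)-3-methylbutyl 4-methylbenzenesulfonate (primary monotosylate) | COCOC(C)(C)[C@@H](O)COS(=O)(=O)c1ccc(C)cc1 | intermediate, not isolated
6 | (S)-2-[2-(methoxymethoxy)propan-2-yl]oxirane | COCOC(C)(C)[C@@H]1CO1 | intermediate
7 | 3-fluorophenol | Oc1cccc(F)c1 | starting material
8 | 1-fluoro-3-(methoxymethoxy)benzene | COCOc1cccc(F)c1 | intermediate
9 | [2-fluoro-6-(methoxymethoxy)phenyl]lithium | [Li]c1c(F)cccc1OCOC | intermediate, not isolated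
10 | lithium (S)-1-[2-fluoro-6-(methoxymethoxy)phenyl]-3-(methoxymethoxy)-3-methylbutan-2-olate | COCOC(C)(C)[C@@H]([O-])Cc1c(F)cccc1OCOC.[Li+] | intermediate, not isolated
11 | (S)-4-(methoxymethoxy)-2-[2-(methoxymethoxy)propan-2-yl]-2,3-dihydro-1-benzofuran | COCOC(C)(C)[C@@H]1Cc2c(OCOC)cccc2O1 | intermediate
12 | C5-lithiated 11, [(S)-4-(methoxymethoxy)-2-[2-(methoxymethoxy)propan-2-yl]-2,3-dihydro-1-benzofuran-5-yl]lithium | COCOC(C)(C)[C@@H]1Cc2c(OCOC)c([Li])ccc2O1 | intermediate, not isolated
13 | 2-[(S)-4-(methoxymethoxy)-2-[2-(methoxymethoxy)propan-2-yl]-2,3-dihydro-1-benzofuran-5-yl]-4,4,5,5-tetramethyl-1,3,2-dioxaborolane | COCOC(C)(C)[C@@H]1Cc2c(OCOC)c(B3OC(C)(C)C(C)(C)O3)ccc2O1 | intermediate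
14 | 2',4',6'-trihydroxyacetophenone | CC(=O)c1c(O)cc(O)cc1O | starting material
15 | 1-[2,4-bis(benzyloxy)-6-hydroxyphenyl]ethan-1-one | CC(=O)c1c(O)cc(OCc2ccccc2)cc1OCc1ccccc1 | intermediate
16 | (E)-1-[2,4-bis(benzyloxy)-6-hydroxyphenyl]-3-(dimethylamino)prop-2-en-1-one (enaminone) | CN(C)/C=C/C(=O)c1c(O)cc(OCc2ccccc2)cc1OCc1ccccc1 | intermediate, not isolated
17 | 5,7-bis(benzyloxy)-3-iodo-4H-chromen-4-one | O=c1c(I)coc2cc(OCc3ccccc3)cc(OCc3ccccc3)c12 | intermediate
18 | 5,7-bis(benzyloxy)-3-[(S)-4-(methoxymethoxy)-2-[2-(methoxymethoxy)propan-2-yl]-2,3-dihydro-1-benzofuran-5-yl]-4H-chromen-4-one | COCOC(C)(C)[C@@H]1Cc2c(OCOC)c(-c3coc4cc(OCc5ccccc5)cc(OCc5ccccc5)c4c3=O)ccc2O1 | intermediate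
19 | 5,7-bis(benzyloxy)-3-[(S)-4-hydroxy-2-(2-hydroxypropan-2-yl)-2,3-dihydro-1-benzofuran-5-yl]-4H-chromen-4-one | CC(C)(O)[C@@H]1Cc2c(O)c(-c3coc4cc(OCc5ccccc5)cc(OCc5ccccc5)c4c3=O)ccc2O1 | intermediate
20 | 2,3-dihydro form of 21 in which the 2'-oxygen has added to C2 of the chromone (cis ring fusion, the two new centres not fixed, S centre unchanged) | CC(C)(O)[C@@H]1Cc2c(ccc3c2OC2Oc4cc(OCc5ccccc5)cc(OCc5ccccc5)c4C(=O)C32)O1 | intermediate, not isolated
21 | 5,7-di-O-benzyl ether of the target (S-configured benzofuro[2,3-b]chromen-4-one with the 2-(2-hydroxypropan-2-yl)-2,3-dihydrofuran fused at C3'–C4') | CC(C)(O)[C@@H]1Cc2c(ccc3c2oc2oc4cc(OCc5ccccc5)cc(OCc5ccccc5)c4c(=O)c23)O1 | intermediate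
22 | CNP0193284.1, the 5,7-dihydroxy coumaronochromone carrying an (S)-2-(2-hydroxypropan-2-yl)-2,3-dihydrofuran fused at C3'–C4' (CH2 on C3', O on C4') | CC(C)(O)[C@@H]1Cc2c(ccc3c2oc2oc4cc(O)cc(O)c4c(=O)c23)O1 | target

**Step count and risks**

Total: 13 steps. Longest linear sequence: 10 steps (1, 2, 3, 4, 6, 7, 10, 11, 12, 13).

Steps most likely to fail:

1. Step 6. The ortho-fluoroaryllithium may be lost through fluoride elimination before it has opened the epoxide, and the ring closure may stall because the alkoxide stays bound to boron or the non-activated ring resists fluoride displacement. The fallback sets out from 6 and comes back at 11; it replaces fluorine by bromine and makes the aryl–O bond by copper catalysis instead of SNAr. 1-Bromo-3-(methoxymethoxy)benzene F1 (from 3-bromophenol and MOMCl as in step 5) is lithiated between bromine and OMOM with LiN(i-Pr)2 in THF at −78 °C and trapped at that temperature with 6 and BF3·OEt2. This should give (S)-1-[2-bromo-6-(methoxymethoxy)phenyl]-3-(methoxymethoxy)-3-methylbutan-2-ol F2, which is isolated and cyclised to 11 by intramolecular Ullmann etherification (CuI, 1,10-phenanthroline, Cs2CO3, toluene, 110 °C).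

2. Step 12. DDQ may over-oxidise: dehydrogenation of the dihydrofuran ring or oxidation of the free phenol can compete with the ring closure. The fallback sets out from 15 and 13 and comes back at 21; it closes the furan by addition–elimination at C2 without any oxidant. Ketone 15 is condensed with CS2 (KOtBu, THF) to 5,7-bis(benzyloxy)-4-hydroxy-2H-chromene-2-thione F3, which is S-methylated (MeI, K2CO3, acetone) to 5,7-bis(benzyloxy)-2-(methylsulfanyl)-4H-chromen-4-one F4 and iodinated at C3 (N-iodosuccinimide, CF3CO2H cat., MeCN) to 5,7-bis(benzyloxy)-3-iodo-2-(methylsulfanyl)-4H-chromen-4-one F5. Suzuki–Miyaura coupling of F5 with 13 (Pd(OAc)2, SPhos, K3PO4, toluene/H2O, 90 °C) should give 5,7-bis(benzyloxy)-3-[(S)-4-(methoxymethoxy)-2-[2-(methoxymethoxy)propan-2-yl]-2,3-dihydro-1-benzofuran-5-yl]-2-(methylsulfanyl)-4H-chromen-4-one F6. HCl in MeOH removes both MOM groups to give 5,7-bis(benzyloxy)-3-[(S)-4-hydroxy-2-(2-hydroxypropan-2-yl)-2,3-dihydro-1-benzofuran-5-yl]-2-(methylsulfanyl)-4H-chromen-4-one F7, and K2CO3 in DMF at 80 °C lets the 2'-phenoxide displace methanethiolate at C2 to give 21.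

3. Step 7. Metalation may occur at the wrong position (C7, beside the ring oxygen), or the base may open the dihydrofuran by β-elimination. The fallback sets out from 6 and comes back at 13; it brings the C5 handle in as bromine before the ring is made. 1-Bromo-4-fluoro-2-(methoxymethoxy)benzene F8 (from 2-bromo-5-fluorophenol and MOMCl) is deprotonated between fluorine and OMOM with LiN(i-Pr)2 (THF, −78 °C), which does not exchange the bromine, and carried through the one-flask sequence of step 6 with 6 (BF3·OEt2, then KOtBu, DMPU, 65 °C). This should give (S)-5-bromo-4-(methoxymethoxy)-2-[2-(methoxymethoxy)propan-2-yl]-2,3-dihydro-1-benzofuran F9, which is converted into 13 by Miyaura borylation (Pd(dppf)Cl2, B2pin2, KOAc, 1,4-dioxane, 90 °C).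

**Further compounds**

F1 | step 6 | 1-bromo-3-(methoxymethoxy)benzene | COCOc1cccc(Br)c1
F2 | step 6 | (S)-1-[2-bromo-6-(methoxymethoxy)phenyl]-3-(methoxymethoxy)-3-methylbutan-2-ol | COCOC(C)(C)[C@@H](O)Cc1c(Br)cccc1OCOC
F3 | step 12 | 5,7-bis(benzyloxy)-4-hydroxy-2H-chromene-2-thione | Oc1cc(=S)oc2cc(OCc3ccccc3)cc(OCc3ccccc3)c12
F4 | step 12 | 5,7-bis(benzyloxy)-2-(methylsulfanyl)-4H-chromen-4-one | CSc1cc(=O)c2c(OCc3ccccc3)cc(OCc3ccccc3)cc2o1
F5 | step 12 | 5,7-bis(benzyloxy)-3-iodo-2-(methylsulfanyl)-4H-chromen-4-one | CSc1oc2cc(OCc3ccccc3)cc(OCc3ccccc3)c2c(=O)c1I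
F6 | step 12 | 5,7-bis(benzyloxy)-3-[(S)-4-(methoxymethoxy)-2-[2-(methoxymethoxy)propan-2-yl]-2,3-dihydro-1-benzofuran-5-yl]-2-(methylsulfanyl)-4H-chromen-4-one | COCOC(C)(C)[C@@H]1Cc2c(OCOC)c(-c3c(SC)oc4cc(OCc5ccccc5)cc(OCc5ccccc5)c4c3=O)ccc2O1
F7 | step 12 | 5,7-bis(benzyloxy)-3-[(S)-4-hydroxy-2-(2-hydroxypropan-2-yl)-2,3-dihydro-1-benzofuran-5-yl]-2-(methylsulfanyl)-4H-chromen-4-one | CC(C)(O)[C@@H]1Cc2c(O)c(-c3c(SC)oc4cc(OCc5ccccc5)cc(OCc5ccccc5)c4c3=O)ccc2O1
F8 | step 7 | 1-bromo-4-fluoro-2-(methoxymethoxy)benzene | COCOc1cc(F)ccc1Br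
F9 | step 7 | (S)-5-bromo-4-(methoxymethoxy)-2-[2-(methoxymethoxy)propan-2-yl]-2,3-dihydro-1-benzofuran | COCOC(C)(C)[C@@H]1Cc2c(OCOC)c(Br)ccc2O1
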